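Separate what feeds G.X from what drains it before trusting any integrated curve.

| setting | Friday's | Saturday's | Monday's |
|---|---|---|---|
| G | 16 mM | 16 mM | 16 mM |
| J | 25.0 mM | 50.0 mM | 100 mM |
| D | 2.1 mM (held) | 2.1 mM (held) | 2.1 mM (held) |
| time | 8.0 min | 8.0 min | 8.0 min |

    D ⇌ X, rate k1*(csat - [X]) (k1 = 0.0362 s⁻¹, csat = 2.1 mM)
    G + X → G.X (k2 = 1.32 M⁻¹ s⁻¹)
    J + G.X → J.G.X (k3 = 0.0904 M⁻¹ s⁻¹)
    G ⇌ Z (K4 = 0.57, k4 = 0.00211 s⁻¹)
    2 G → G2 (k5 = 1.54 × 10⁻⁴ M⁻¹ s⁻¹)

- in percentages every species weighs as the G in it: one G2 counts as two
- for a step with 2 of a species take k times the square, and two of it per event
- at the start none of X is dissolved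
- "hardly changes" means that all values lie within two and a half points (for a concentration: within two and a half percent of the largest)
- run time (Friday's): 8.0 min

1. amount of J.G.X at the end, in percent of the G charged for Friday's, Saturday's, Monday's, in this order
2. the course of these numbers from the first flask to the last (falls all the way / rises, then falls / falls, then rises / rises all the way / hardly changes)

J stands on the left of the step that uses G.X and not on the left of G + X → G.X. Friday's and Monday's flasks differ in their J charge, so this text's reckoning gives them the same course of G.X made and lets them part at the J step. Both hold more J than G, so this text's own reckoning takes J at its charge. That makes the J step pseudo-first-order, with constant κ equal to its rate constant times the J charged.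

Now let G.X arrive at an even rate through a run of length t, which is an assumption. Integrating the balance of G.X, and then κ[G.X], gives φ = 1 − (1 − e^−u)/u, with u = κt. On Friday's flask u = 1.08, so φ = 0.390, and this passage share, the part of the G.X made that stands as J.G.X at the end, is the quantity to carry. On Monday's flask u = 4.34 and φ = 0.773. With equal G.X made, Monday's yield should be about twice Friday's. Saturday's flask, at φ = 0.592, lies between them, so the row rises. The amount of G.X made is not reckoned here, so this reckoning ends with a ratio and a direction, without percentages.

The forecast commits to percentages: 20.8%, 32.1% and 41.3%, a course that rises all the way, holding of the G.X captured that “this amount does not depend on J”.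

The simulation gives 20.0%, 30.7% and 40.0%, and the course rises all the way.

Friday's flask falls short of full conversion mainly through the time allowed: run to 80.0 min, it holds 97.6% J.G.X instead of 20.0%. At 8.00 min its u is still 1.08, and 29.5% of the G charged stands as G.X. J.G.X over J.G.X plus G.X therefore reads 0.404 there, beside a φ of 0.390. Monday's flask, with 40.0% J.G.X and 9.51% G.X, reads 0.808, beside a φ of 0.773.

The numbers of this flask are made up; the flask was simulated.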